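## Retrosynthetic overview

1. Target ⇐ desilylation and O-demethylation ⇐ protected pentacycle ⇐ intramolecular Diels–Alder macrocyclisation of a 3-acyl-5-methylidene tetronate onto the side-chain diene (C15–C27 and C21–C26 bonds): ring C and the 11-membered carbocycle close together.
2. Cyclisation precursor ⇐ α-quaternary decalin aldehyde + C3-lithiated 4-methoxy-5-methylidenefuranone (C31–C34 bond), then oxidation.
3. Decalin aldehyde ⇐ intramolecular Diels–Alder of an acyclic (2E,8E,10E)-trienal (C5–C6 and C9–C36 bonds): rings A and B close together.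
4. Trienal ⇐ Suzuki union (C7–C8) of an iodo-enal from (S)-citronellal with a dienyl boronate; boronate ⇐ Julia olefination (C12=C13) and carboalumination/Negishi coupling (C17–C18) from Roche ester, but-3-yn-1-ol and methyl (R)-3-hydroxybutanoate.
5. Ring order: A + B, then C + macrocycle; the tetronate ring is brought in intact.

Assumption 1: the SMILES defines the target fully; atoms are labelled C1…C38 in SMILES order (2S,5R,6S,9S,10R,15R,21R,23R,27S,36S), and the C2 methyl is axial on the trans-decalin.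
Assumption 2: the facial sense of the oxazaborolidinium catalyst in step 19 is taken from the usual model for 2-methyl-2-enals; if it proves opposite, the enantiomeric catalyst is used.

Abbreviations: TBDPS = tert-butyldiphenylsilyl; TBS = tert-butyldimethylsilyl; PT = 1-phenyl-1H-tetrazol-5-yl; pin = pinacolato.

## Route

Step 1
Reactants: 1 methyl (R)-3-hydroxybutanoate
Product: 2 methyl (R)-3-(TBDPS-oxy)butanoate
Conditions: TBDPSCl, imidazole, DMF, rt
Reagents that add atoms: tert-butyl(chloro)diphenylsilane, CC(C)(C)[Si](Cl)(c1ccccc1)c1ccccc1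
Why: Silyl ether formation (substitution at silicon) protects the chiral-pool carbinol that becomes C23, whose (R) configuration is not touched.

Step 2
Reactants: 2 methyl (R)-3-(TBDPS-oxy)butanoate
Product: 3 (R)-3-(TBDPS-oxy)butanal
Conditions: i-Bu2AlH (1.1 equiv), CH2Cl2, −78 °C; aq. potassium sodium tartrate
Reagents that add atoms: none
Why: Partial ester reduction stops at the aldehyde because the tetrahedral aluminium hemiacetal is stable at −78 °C.

Step 3
Reactants: 3 (R)-3-(TBDPS-oxy)butanal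
Product: 4 ethyl (2E,5R)-2-bromo-5-(TBDPS-oxy)hex-2-enoate
Conditions: KOt-Bu, 18-crown-6, THF, −78 °C
Reagents that add atoms: ethyl 2-[bis(2,2,2-trifluoroethoxy)phosphoryl]-2-bromoacetate, CCOC(=O)C(Br)P(=O)(OCC(F)(F)F)OCC(F)(F)F (known reagent, one step from the commercial non-brominated phosphonate)
Why: Still–Gennari-type Horner–Wadsworth–Emmons olefination with the α-bromo trifluoroethyl phosphonate gives the (E)-α-bromoenoate (chain cis to the ester, Br trans to the chain), which fixes the later C18=C21 geometry.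

Step 4
Reactants: 4 ethyl (2E,5R)-2-bromo-5-(TBDPS-oxy)hex-2-enoate
Product: 5 (2E,5R)-2-bromo-5-(TBDPS-oxy)hex-2-en-1-ol
Conditions: i-Bu2AlH (2.2 equiv), CH2Cl2, −78 °C
Reagents that add atoms: none
Why: 1,2-Reduction of the enoate to the allylic alcohol (future C19) leaves the vinyl bromide and the alkene geometry intact.

Step 5
Reactants: 5 (2E,5R)-2-bromo-5-(TBDPS-oxy)hex-2-en-1-ol
Product: 6 (2E,5R)-2-bromo-1,5-bis(TBDPS-oxy)hex-2-ene
Conditions: TBDPSCl, imidazole, DMF, rt
Reagents that add atoms: tert-butyl(chloro)diphenylsilane, CC(C)(C)[Si](Cl)(c1ccccc1)c1ccccc1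
Why: Silyl ether formation gives an allylic ether that survives organoaluminium, chromium and acid conditions and is later distinguished from the primary TBS ether.

Step 6
Reactants: 7 but-3-yn-1-ol
Product: 8 5-(but-3-yn-1-ylsulfanyl)-1-phenyl-1H-tetrazole
Conditions: PT-SH, PPh3, DIAD, THF, 0 °C → rt
Reagents that add atoms: 1-phenyl-1H-tetrazole-5-thiol, Sc1nnnn1-c1ccccc1
Why: Mitsunobu thioetherification of the primary alcohol installs the tetrazolyl sulfide.

Step 7
Reactants: 8 5-(but-3-yn-1-ylsulfanyl)-1-phenyl-1H-tetrazole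
Product: 9 5-(but-3-yn-1-ylsulfonyl)-1-phenyl-1H-tetrazole
Conditions: (NH4)6Mo7O24·4H2O (cat.), 30% H2O2, EtOH, 0 °C → rt
Reagents that add atoms: hydrogen peroxide, OO
Why: Molybdate-catalysed sulfide-to-sulfone oxidation is selective for sulfur and leaves the alkyne alone.

Step 8
Reactants: 10 methyl (S)-3-hydroxy-2-methylpropanoate
Product: 11 methyl (S)-3-(TBS-oxy)-2-methylpropanoate
Conditions: TBSCl, imidazole, CH2Cl2, rt
Reagents that add atoms: tert-butyl(chloro)dimethylsilane, CC(C)(C)[Si](C)(C)Cl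
Why: Silyl ether formation protects the future C9 oxygen of the chiral-pool unit that supplies C10.

Step 9
Reactants: 11 methyl (S)-3-(TBS-oxy)-2-methylpropanoate
Product: 12 (S)-3-(TBS-oxy)-2-methylpropanal
Conditions: i-Bu2AlH (1.1 equiv), CH2Cl2, −78 °C; aq. potassium sodium tartrate; used crude
Reagents that add atoms: none
Why: Partial ester reduction gives the aldehyde, used at once without chromatography so that the α-stereocentre does not erode.

Step 10
Reactants: 12 (S)-3-(TBS-oxy)-2-methylpropanal; 9 5-(but-3-yn-1-ylsulfonyl)-1-phenyl-1H-tetrazole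
Product: 13 (2R,3E)-2-methylhept-3-en-6-yn-1-yl TBS ether
Conditions: KN(SiMe3)2, DME, −60 °C → rt
Reagents that add atoms: none
Why: Julia–Kocienski olefination of an α-branched aldehyde with a PT sulfone gives the (E)-alkene C12=C13 by anti-selective addition, Smiles rearrangement and anti-elimination; C10 comes from the Roche ester.

Step 11
Reactants: 13 (2R,3E)-2-methylhept-3-en-6-yn-1-yl TBS ether; 6 (2E,5R)-2-bromo-1,5-bis(TBDPS-oxy)hex-2-ene
Product: 15 (2R,3E,6E,8Z,11R)-triene tris-silyl ether, via alkenylalane 14 (not isolated)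
Conditions: Me3Al, Cp2ZrCl2 (20 mol %), H2O (1 equiv), CH2Cl2, −20 °C; then 6, ZnCl2, Pd(PPh3)4 (5 mol %), THF, rt
Reagents that add atoms: trimethylaluminium, C[Al](C)C
Why: Negishi zirconium-catalysed syn-carboalumination of the terminal alkyne (methyl to C15, aluminium to C17) followed by palladium/zinc-mediated alkenyl–alkenyl coupling with retention at both partners sets the C15=C17 (E) and C18=C21 geometries of the diene.

Step 12
Reactants: 15 (2R,3E,6E,8Z,11R)-triene tris-silyl ether
Product: 16 (2R,3E,6E,8Z,11R)-trienol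
Conditions: camphorsulfonic acid (cat.), MeOH–CH2Cl2 (1:1), 0 °C
Reagents that add atoms: none
Why: Acid-catalysed methanolysis removes the primary TBS ether far faster than the two TBDPS ethers.

Step 13
Reactants: 16 (2R,3E,6E,8Z,11R)-trienol
Product: 17 (2R,3E,6E,8Z,11R)-trienal
Conditions: Dess–Martin periodinane, NaHCO3, CH2Cl2, 0 °C; used crude at once
Reagents that add atoms: none
Why: Buffered, non-basic Dess–Martin oxidation gives the epimerisable 2-methyl-3-enal without conjugation or loss of C10 configuration.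

Step 14
Reactants: 17 (2R,3E,6E,8Z,11R)-trienal
Product: 18 (1E,3S,4E,7E,9Z,12R)-tetraenyl pinacol boronate
Conditions: Cl2CHB(pin), CrCl2, LiI, THF, rt
Reagents that add atoms: 2-(dichloromethyl)-4,4,5,5-tetramethyl-1,3,2-dioxaborolane, ClC(Cl)B1OC(C)(C)C(C)(C)O1
Why: The boron variant of the Takai olefination (gem-dichromium reagent, neutral medium) converts the sensitive aldehyde into the (E)-alkenyl boronate C8=C9 without epimerising C10.

Step 15
Reactants: 19 (S)-citronellal
Product: 20 (1E,4S)-1-iodo-4,8-dimethylnona-1,7-diene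
Conditions: CHI3, CrCl2, dioxane–THF (6:1), 0 °C → rt
Reagents that add atoms: iodoform, IC(I)I
Why: Takai iodo-olefination gives the (E)-vinyl iodide (C6=C7); the C2 methyl stereocentre comes from citronellal.

Step 16
Reactants: 20 (1E,4S)-1-iodo-4,8-dimethylnona-1,7-diene
Product: 21 (4S,6E)-7-iodo-4-methylhept-6-enal
Conditions: O3, pyridine, CH2Cl2–MeOH, −78 °C (stopped when 20 is consumed); then PPh3
Reagents that add atoms: ozone, [O-][O+]=O
Why: Ozonolysis with reductive work-up cleaves the electron-rich trisubstituted alkene much faster than the vinyl iodide.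

Step 17
Reactants: 21 (4S,6E)-7-iodo-4-methylhept-6-enal
Product: 22 (2E,6S,8E)-9-iodo-2,6-dimethylnona-2,8-dienal
Conditions: Ph3P=C(Me)CHO, PhMe, 80 °C
Reagents that add atoms: 2-(triphenyl-λ5-phosphanylidene)propanal, CC(C=O)=P(c1ccccc1)(c1ccccc1)c1ccccc1
Why: Wittig reaction of the stabilised ylide gives the (E)-2-methyl enal, the dienophile geometry that places the C36 methyl cis to the tether.

Step 18
Reactants: 22 (2E,6S,8E)-9-iodo-2,6-dimethylnona-2,8-dienal; 18 (1E,3S,4E,7E,9Z,12R)-tetraenyl pinacol boronate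
Product: 23 (2E,6S,8E,10E,12R,13E,16E,18Z,21R)-hexaenal
Conditions: Pd(PPh3)4 (10 mol %), TlOEt, THF–H2O (3:1), rt
Reagents that add atoms: none
Why: Suzuki–Miyaura alkenyl–alkenyl coupling proceeds with retention at both carbons and gives the (E,E)-diene C6=C7–C8=C9 under mild base that the enal tolerates.

Step 19
Reactants: 23 (2E,6S,8E,10E,12R,13E,16E,18Z,21R)-hexaenal
Product: 24 (1S,2S,4aS,6S,8aR)-octahydronaphthalene-1-carbaldehyde
Conditions: (S)-o-tolyl-CBS-oxazaborolidine (20 mol %), Tf2NH (20 mol %), CH2Cl2, −78 → −40 °C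
Reagents that add atoms: none
Why: Lewis-acid-catalysed endo intramolecular Diels–Alder reaction of the (E)-2-methyl enal with the (E,E)-diene through a chair six-membered tether closes rings A and B together and sets C5, C6, C9 and C36 (trans ring fusion, acyl cis to the C9 chain by the endo rule, C36 methyl cis to the tether from the (E)-dienophile); the catalyst has to choose the diene face against the tether, because the C2 methyl is pseudo-axial in the required chair (mismatched pairing), so only a modest dr of about 2–3:1 is expected and the minor decalin is removed by chromatography.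

Step 20
Reactants: 25 4-methoxyfuran-2(5H)-one
Product: 28 4-methoxy-5-methylidenefuran-2(5H)-one, via lithium alkoxide 26 (not isolated), via mesylate 27 (not isolated)
Conditions: LiN(i-Pr)2, THF, −78 °C; HCHO (g); then MsCl, Et3N, DBU, −78 → 0 °C
Reagents that add atoms: formaldehyde, C=O; methanesulfonyl chloride, CS(=O)(=O)Cl (its atoms stay only in 27)
Why: Deprotonation at C5 gives the aromatic 2-oxidofuran enolate, which undergoes aldol addition to formaldehyde; mesylation and E1cB elimination then give the exocyclic alkene.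

Step 21
Reactants: 28 4-methoxy-5-methylidenefuran-2(5H)-one; 24 (1S,2S,4aS,6S,8aR)-octahydronaphthalene-1-carbaldehyde
Product: 29 decalinyl(tetronate)carbinol (both carbinol epimers)
Conditions: 28 (3 equiv), LiN(i-Pr)2, THF, −78 °C; then 24, −78 → −50 °C
Reagents that add atoms: none
Why: The only acidic hydrogen left on 28 is the vinylic C3–H flanked by the lactone carbonyl and the methoxy group, so directed lithiation and 1,2-addition to the non-enolisable neopentyl aldehyde forge C31–C34; the new carbinol centre is oxidised away in the next step.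

Step 22
Reactants: 29 decalinyl(tetronate)carbinol
Product: 31 O-methyl bis-TBDPS pentacycle, via ketone 30 (not isolated)
Conditions: Dess–Martin periodinane, NaHCO3, CH2Cl2, 0 °C; SiO2 pad; then PhMe (0.5 mM), BHT, 115 °C
Reagents that add atoms: none
Why: Oxidation gives the 3-acyl-5-methylidene tetronate, whose exocyclic alkene (activated through the enol ether by both carbonyls) undergoes a thermal intramolecular Diels–Alder macrocyclisation that closes ring C and the 11-membered ring in one operation; the tether fixes the regiochemistry (C15–C27, C21–C26), the diene geometry places C14 and C22 cis, the eight-atom (E)-alkene bridge can only reach C27 through C32 with the lactone oxygen endo (C14 and C32 trans), and the face is the one in which C10–H eclipses C12=C13 with the C10 methyl and the decalin outside the forming ring, giving 15R, 21R, 27S.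

Step 23
Reactants: 31 O-methyl bis-TBDPS pentacycle
Product: 32 O-methyl diol
Conditions: HF·pyridine, pyridine, THF, 0 °C → rt
Reagents that add atoms: none
Why: Fluoride-driven cleavage of both silyl ethers (strong Si–F bond) under buffered conditions leaves the vinylogous ester and the alkenes untouched.

Step 24
Reactants: 32 O-methyl diol
Product: 33 CNP0189906.1
Conditions: LiCl, DMSO, 60 °C; 1 M HCl work-up
Reagents that add atoms: none
Why: Chloride attacks the methyl group of the vinylogous ester (SN2), releasing the stabilised acyl tetronate anion, which is protonated on work-up; no stereocentre is involved.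

## Compound list

1 | methyl (R)-3-hydroxybutanoate | C[C@@H](O)CC(=O)OC | starting material
2 | methyl (R)-3-[(tert-butyldiphenylsilyl)oxy]butanoate | C[C@@H](O[Si](c1ccccc1)(c1ccccc1)C(C)(C)C)CC(=O)OC | intermediate
3 | (R)-3-[(tert-butyldiphenylsilyl)oxy]butanal | C[C@@H](O[Si](c1ccccc1)(c1ccccc1)C(C)(C)C)CC=O | intermediate
4 | ethyl (2E,5R)-2-bromo-5-[(tert-butyldiphenylsilyl)oxy]hex-2-enoate | C[C@@H](O[Si](c1ccccc1)(c1ccccc1)C(C)(C)C)C/C=C(/Br)C(=O)OCC | intermediate
5 | (2E,5R)-2-bromo-5-[(tert-butyldiphenylsilyl)oxy]hex-2-en-1-ol | C[C@@H](O[Si](c1ccccc1)(c1ccccc1)C(C)(C)C)C/C=C(/Br)CO | intermediate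
6 | (2E,5R)-2-bromo-1,5-bis[(tert-butyldiphenylsilyl)oxy]hex-2-ene | C[C@@H](O[Si](c1ccccc1)(c1ccccc1)C(C)(C)C)C/C=C(/Br)CO[Si](c1ccccc1)(c1ccccc1)C(C)(C)C | intermediate
7 | but-3-yn-1-ol | C#CCCO | starting material
8 | 5-(but-3-yn-1-ylsulfanyl)-1-phenyl-1H-tetrazole | C#CCCSc1nnnn1-c1ccccc1 | intermediate
9 | 5-(but-3-yn-1-ylsulfonyl)-1-phenyl-1H-tetrazole | C#CCCS(=O)(=O)c1nnnn1-c1ccccc1 | intermediate
10 | methyl (S)-3-hydroxy-2-methylpropanoate (Roche ester) | OC[C@H](C)C(=O)OC | starting material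
11 | methyl (S)-3-[(tert-butyldimethylsilyl)oxy]-2-methylpropanoate | CC(C)(C)[Si](C)(C)OC[C@H](C)C(=O)OC | intermediate
12 | (S)-3-[(tert-butyldimethylsilyl)oxy]-2-methylpropanal | CC(C)(C)[Si](C)(C)OC[C@H](C)C=O | intermediate
13 | tert-butyldimethyl{[(2R,3E)-2-methylhept-3-en-6-yn-1-yl]oxy}silane | CC(C)(C)[Si](C)(C)OC[C@H](C)/C=C/CC#C | intermediate
14 | [(1E,4E,6R)-7-[(tert-butyldimethylsilyl)oxy]-2,6-dimethylhepta-1,4-dien-1-yl]dimethylalane | CC(C)(C)[Si](C)(C)OC[C@H](C)/C=C/C/C(C)=C/[Al](C)C | intermediate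
15 | (2R,3E,6E,8Z,11R)-1-[(tert-butyldimethylsilyl)oxy]-11-[(tert-butyldiphenylsilyl)oxy]-8-{[(tert-butyldiphenylsilyl)oxy]methyl}-2,6-dimethyldodeca-3,6,8-triene | CC(C)(C)[Si](C)(C)OC[C@H](C)/C=C/C/C(C)=C/C(CO[Si](c1ccccc1)(c1ccccc1)C(C)(C)C)=C/C[C@@H](C)O[Si](c1ccccc1)(c1ccccc1)C(C)(C)C | intermediate
16 | (2R,3E,6E,8Z,11R)-11-[(tert-butyldiphenylsilyl)oxy]-8-{[(tert-butyldiphenylsilyl)oxy]methyl}-2,6-dimethyldodeca-3,6,8-trien-1-ol | OC[C@H](C)/C=C/C/C(C)=C/C(CO[Si](c1ccccc1)(c1ccccc1)C(C)(C)C)=C/C[C@@H](C)O[Si](c1ccccc1)(c1ccccc1)C(C)(C)C | intermediate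
17 | (2R,3E,6E,8Z,11R)-11-[(tert-butyldiphenylsilyl)oxy]-8-{[(tert-butyldiphenylsilyl)oxy]methyl}-2,6-dimethyldodeca-3,6,8-trienal | O=C[C@H](C)/C=C/C/C(C)=C/C(CO[Si](c1ccccc1)(c1ccccc1)C(C)(C)C)=C/C[C@@H](C)O[Si](c1ccccc1)(c1ccccc1)C(C)(C)C | intermediate
18 | 2-[(1E,3S,4E,7E,9Z,12R)-12-[(tert-butyldiphenylsilyl)oxy]-9-{[(tert-butyldiphenylsilyl)oxy]methyl}-3,7-dimethyltrideca-1,4,7,9-tetraen-1-yl]-4,4,5,5-tetramethyl-1,3,2-dioxaborolane | CC1(C)OB(/C=C/[C@H](C)/C=C/C/C(C)=C/C(CO[Si](c2ccccc2)(c2ccccc2)C(C)(C)C)=C/C[C@@H](C)O[Si](c2ccccc2)(c2ccccc2)C(C)(C)C)OC1(C)C | intermediate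
19 | (S)-citronellal, (S)-3,7-dimethyloct-6-enal | C[C@H](CC=O)CCC=C(C)C | starting material
20 | (1E,4S)-1-iodo-4,8-dimethylnona-1,7-diene | C[C@H](C/C=C/I)CCC=C(C)C | intermediate
21 | (4S,6E)-7-iodo-4-methylhept-6-enal | C[C@H](C/C=C/I)CCC=O | intermediate
22 | (2E,6S,8E)-9-iodo-2,6-dimethylnona-2,8-dienal | C[C@H](C/C=C/I)CC/C=C(\C)C=O | intermediate
23 | (2E,6S,8E,10E,12R,13E,16E,18Z,21R)-21-[(tert-butyldiphenylsilyl)oxy]-18-{[(tert-butyldiphenylsilyl)oxy]methyl}-2,6,12,16-tetramethyldocosa-2,8,10,13,16,18-hexaenal | C[C@H](C/C=C/C=C/[C@H](C)/C=C/C/C(C)=C/C(CO[Si](c1ccccc1)(c1ccccc1)C(C)(C)C)=C/C[C@@H](C)O[Si](c1ccccc1)(c1ccccc1)C(C)(C)C)CC/C=C(\C)C=O | intermediate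
24 | (1S,2S,4aS,6S,8aR)-2-[(2R,3E,6E,8Z,11R)-11-[(tert-butyldiphenylsilyl)oxy]-8-{[(tert-butyldiphenylsilyl)oxy]methyl}-6-methyldodeca-3,6,8-trien-2-yl]-1,6-dimethyl-1,2,4a,5,6,7,8,8a-octahydronaphthalene-1-carbaldehyde | C[C@H]1CC[C@@H]2[C@H](C=C[C@@H]([C@H](C)/C=C/C/C(C)=C/C(CO[Si](c3ccccc3)(c3ccccc3)C(C)(C)C)=C/C[C@@H](C)O[Si](c3ccccc3)(c3ccccc3)C(C)(C)C)[C@@]2(C)C=O)C1 | intermediate
25 | 4-methoxyfuran-2(5H)-one (methyl tetronate) | COC1=CC(=O)OC1 | starting material
26 | lithium (3-methoxy-5-oxo-2,5-dihydrofuran-2-yl)methanolate (racemic) | COC1=CC(=O)OC1C[O-].[Li+] | intermediate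
27 | (3-methoxy-5-oxo-2,5-dihydrofuran-2-yl)methyl methanesulfonate (racemic) | COC1=CC(=O)OC1COS(C)(=O)=O | intermediate
28 | 4-methoxy-5-methylidenefuran-2(5H)-one | COC1=CC(=O)OC1=C | intermediate
29 | 3-{hydroxy[decalinyl]methyl}-4-methoxy-5-methylidenefuran-2(5H)-one, decalinyl = the (1S,2S,4aS,6S,8aR)-octahydronaphthalen-1-yl unit of 24 with its side chain; both carbinol epimers | C[C@H]1CC[C@@H]2[C@H](C=C[C@@H]([C@H](C)/C=C/C/C(C)=C/C(CO[Si](c3ccccc3)(c3ccccc3)C(C)(C)C)=C/C[C@@H](C)O[Si](c3ccccc3)(c3ccccc3)C(C)(C)C)[C@@]2(C)C(O)C4=C(OC)C(=C)OC4=O)C1 | intermediate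
30 | 4-methoxy-5-methylidene-3-[decalinylcarbonyl]furan-2(5H)-one (ketone of 29, decalinyl unit as in 24) | C[C@H]1CC[C@@H]2[C@H](C=C[C@@H]([C@H](C)/C=C/C/C(C)=C/C(CO[Si](c3ccccc3)(c3ccccc3)C(C)(C)C)=C/C[C@@H](C)O[Si](c3ccccc3)(c3ccccc3)C(C)(C)C)[C@@]2(C)C(=O)C4=C(OC)C(=C)OC4=O)C1 | intermediate
31 | O-methyl ether, bis(tert-butyldiphenylsilyl) ether of the target (enol O33 methylated, O20 and O25 silylated; 2S,5R,6S,9S,10R,15R,21R,23R,27S,36S in SMILES atom labels) | C[C@H]1CC[C@@H]2[C@H](C=C[C@H]3[C@H](C)/C=C/C[C@]4(C)C=C(CO[Si](c6ccccc6)(c6ccccc6)C(C)(C)C)[C@H](C[C@@H](C)O[Si](c6ccccc6)(c6ccccc6)C(C)(C)C)C[C@]45OC(=O)C(=C5OC)C(=O)[C@@]23C)C1 | intermediate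
32 | O-methyl ether of the target (enol O33 methylated, both alcohols free; stereocentres as in 33) | C[C@H]1CC[C@@H]2[C@H](C=C[C@H]3[C@H](C)/C=C/C[C@]4(C)C=C(CO)[C@H](C[C@@H](C)O)C[C@]45OC(=O)C(=C5OC)C(=O)[C@@]23C)C1 | intermediate
33 | CNP0189906.1 (2S,5R,6S,9S,10R,15R,21R,23R,27S,36S in SMILES atom labels) | C[C@H]1CC[C@@H]2[C@H](C=C[C@H]3[C@H](C)/C=C/C[C@]4(C)C=C(CO)[C@H](C[C@@H](C)O)C[C@]45OC(=O)C(=C5O)C(=O)[C@@]23C)C1 | target

## Step count and main risks

Total step count: 24 (one-pot operations counted once; preparation of the step 3 phosphonate not counted).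
Longest linear sequence: 15 steps (1, 2, 3, 4, 5, 11, 12, 13, 14, 18, 19, 21, 22, 23, 24).

The three steps most likely to fail:

Step 19 (rings A and B). The axial C2 methyl of the target means the required transition state carries that methyl pseudo-axially, so the tether favours the other diene face and the catalyst may not override it; the dr may be low. Fallback, setting out from hexaenal 23 and returning at ketone 30: lithiated 28 is added to 23 to give the open-chain tetronate carbinol F1, which is oxidised with Dess–Martin periodinane to the open-chain 3-acyl-5-methylidene tetronate F2. The ring A/B cycloaddition is then run on F2 with [Cu((S,S)-t-Bu-box)](SbF6)2 in CH2Cl2 at −20 °C. The lactone and ketone carbonyls of F2 form a six-membered chelate (two-point binding of the kind used with acyl-oxazolidinone and alkylidene-malonate dienophiles), so the ligand rather than the tether shields one face of the enone. The product is ketone 30, which is heated on as in step 22.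

Step 21 (C31–C34 bond). Lithiated 28 may add to itself at the exocyclic alkene or fail to add to the hindered α-quaternary aldehyde. Fallback, setting out from 28 and 24 and returning at carbinol 29: 28 is iodinated at C3 with N-iodosuccinimide and catalytic CF3CO2H to give 3-iodo-4-methoxy-5-methylidenefuran-2(5H)-one F3. F3 is joined to 24 by Nozaki–Hiyama–Kishi coupling (CrCl2, NiCl2 catalyst, DMF, rt), an alkenylchromium addition that needs no strong base and tolerates hindered aldehydes, giving 29.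

Step 22 (ring C and macrocycle). The face and endo/exo preference of the macrocyclisation rest on the conformation of the tether, and oligomerisation of the methylidene tetronate competes. Fallback, setting out from carbinol 29 and returning at target 33: 29 is oxidised to 30 at 0 °C as before, but the O-methyl group is removed first (LiCl, DMSO, 40 °C) to give the free 3-acyl-5-methylidene tetronic acid F4. In F4 the internal hydrogen bond holds the tricarbonyl unit planar, as in the biosynthetic substrate type. F4 is cyclised in dilute toluene at 100 °C to the bis(tert-butyldiphenylsilyl) ether of the target F5, and HF·pyridine then gives 33.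

## Further compounds

F1 | step 19 | 3-[(2E,6S,8E,10E,12R,13E,16E,18Z,21R)-1-hydroxy-21-[(tert-butyldiphenylsilyl)oxy]-18-{[(tert-butyldiphenylsilyl)oxy]methyl}-2,6,12,16-tetramethyldocosa-2,8,10,13,16,18-hexaen-1-yl]-4-methoxy-5-methylidenefuran-2(5H)-one (both carbinol epimers) | C[C@H](C/C=C/C=C/[C@H](C)/C=C/C/C(C)=C/C(CO[Si](c1ccccc1)(c1ccccc1)C(C)(C)C)=C/C[C@@H](C)O[Si](c1ccccc1)(c1ccccc1)C(C)(C)C)CC/C=C(\C)C(O)C1=C(OC)C(=C)OC1=O
F2 | step 19 | 3-[(2E,6S,8E,10E,12R,13E,16E,18Z,21R)-21-[(tert-butyldiphenylsilyl)oxy]-18-{[(tert-butyldiphenylsilyl)oxy]methyl}-2,6,12,16-tetramethyldocosa-2,8,10,13,16,18-hexaenoyl]-4-methoxy-5-methylidenefuran-2(5H)-one | C[C@H](C/C=C/C=C/[C@H](C)/C=C/C/C(C)=C/C(CO[Si](c1ccccc1)(c1ccccc1)C(C)(C)C)=C/C[C@@H](C)O[Si](c1ccccc1)(c1ccccc1)C(C)(C)C)CC/C=C(\C)C(=O)C1=C(OC)C(=C)OC1=O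
F3 | step 21 | 3-iodo-4-methoxy-5-methylidenefuran-2(5H)-one | COC1=C(I)C(=O)OC1=C
F4 | step 22 | 4-hydroxy-5-methylidene-3-[decalinylcarbonyl]furan-2(5H)-one (O-demethylated 30, decalinyl unit as in 24) | C[C@H]1CC[C@@H]2[C@H](C=C[C@@H]([C@H](C)/C=C/C/C(C)=C/C(CO[Si](c3ccccc3)(c3ccccc3)C(C)(C)C)=C/C[C@@H](C)O[Si](c3ccccc3)(c3ccccc3)C(C)(C)C)[C@@]2(C)C(=O)C4=C(O)C(=C)OC4=O)C1
F5 | step 22 | bis(tert-butyldiphenylsilyl) ether of 33 (O20 and O25 silylated, stereocentres as in 33) | C[C@H]1CC[C@@H]2[C@H](C=C[C@H]3[C@H](C)/C=C/C[C@]4(C)C=C(CO[Si](c6ccccc6)(c6ccccc6)C(C)(C)C)[C@H](C[C@@H](C)O[Si](c6ccccc6)(c6ccccc6)C(C)(C)C)C[C@]45OC(=O)C(=C5O)C(=O)[C@@]23C)C1
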